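The numbers in the tables come from a simulation with constants of no real substance.

A portion of partner cannot be spent twice, so we reckon with what is left and not with what is made.

| flask | starting material | partner | remark | time |
|---|---|---|---|---|
| winter | 0.44 M | 0.72 M | run made earlier |  |
| south-east | 0.40 M | 0.720 M |  | 1.0 h |
| north | 0.60 M | 1.00 M |  | 1.0 h |

winter run (percent of the starting material charged)

| time / min | first product / % |
|---|---|
| 1.00 | 12.7 |
| 1.50 | 19.4 |
| 2.50 | 27.4 |
| 4.00 | 34.1 |
| 8.00 | 46.5 |
| 12.0 | 52.1 |

(each reading ± 1 percentage point)

- the earlier runs were read with a standard deviation of 1 percentage point

- the flask that ends with the higher amount of first product, in percent of the starting material charged, or "neither" when 2 percentage points or less lies between them (south-east / north / neither)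
- final first product, as a percentage of the starting material charged, in south-east
- final first product, as a percentage of the starting material charged, in north

We assume each starting material takes one partner, and call what then remains the spare partner, S = cB − cA, with cA and cB the charges: 0.320 M in south-east, 0.400 M in north and 0.280 M in the winter run. We further assume that any later reaction of first product goes with S times the time t. South-east then gets 5.71 times the S·t of the winter run at its last reading, and north 7.14 times, so both go further than that run. North stands 1.25 times above south-east, but that ratio gives an order and no size in points, so we make no call against the margin of 2 points.

The forecast does make a call: north, with 43% in south-east and 46% in north, since “All of them favour north”.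

The flasks give 50.8% in south-east and 50.2% in north, so the answer is neither.

    starting material + partner → first product + released group (k = 0.230 /M/min)
    starting material + partner → other mono adduct + released group (k = 0.0970 /M/min)
    partner + first product → double product + released group (k = 0.0290 /M/min)
    partner + other mono adduct → double product + released group (k = 0.690 /M/min)

In south-east, S less the double product, 0.192 M, gives 0.128 M, and the flask holds 0.133 M of partner at 1.00 h. The neighbouring flask is south-east with 0.29 M of partner, so its S is −0.110 M, and partner, the limiting reagent, is down to 0.56% of its charge. The negative S alone leaves 27.5% of the starting material unreacted. Adding its double product, 12.6%, gives 40.1%, and the neighbouring flask holds 41%.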